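Everything rests on cutting ring D (O4', Cα, Cβ, C5', C4') at two bonds, O4'–Cα and Cα–Cβ, so that Cα with its 4-hydroxyphenyl group arrives as a one-carbon unit. The feature exploited is the ortho pair O4'/C5' of ring B. Together with benzylic Cβ it is a latent ortho-quinone methide, pushed by the para oxygen O2'. In one operation an aryl Grignard reagent adds to a 5'-formyl-4'-OBoc (2S)-flavanone, the quinone methide is released, and a chiral sulfonium benzylide adds and loses its sulfide. This [4+1] annulation joins three fragments, closes ring D and sets Cα and Cβ. The precursor is the complete silylated 6,8-diprenylflavanone aldehyde, made by asymmetric rhodium-catalysed arylation of a chromone.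

Key step: step 10

Numbering: flavanone numbering is used (rings A, C, B; primes on ring B). Cα is the O-bound sp3 carbon of ring D and carries the 4-hydroxyphenyl ring. Cβ is bound to C5' and carries the 3,5-dihydroxyphenyl ring. The target is (2S,αR,βR) with ring D trans. TBS = tert-butyldimethylsilyl.

Assumption: (1S,4S,5S)-isothiocineole 15 is taken as purchasable (it is otherwise one step from (S)-limonene, sulfur and γ-terpinene). Its sense of induction in step 10 is assigned from the ylide model given there.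

Step 1
Reactants: 1 2',4',6'-trihydroxyacetophenone; 2 prenyl bromide
Product: 3 2',4',6'-trihydroxy-3',5'-diprenylacetophenone
Conditions: 2 (2.1 equiv), KOH (2.1 equiv), H2O, 0 °C to rt
Reagents that add atoms: none
Why: C-alkylation of the ambident phloroglucinol-type phenoxide, which reacts at carbon in water, should place one prenyl group on each of the two free ring carbons.

Step 2
Reactants: 3 2',4',6'-trihydroxy-3',5'-diprenylacetophenone
Product: 4 2'-hydroxy-4',6'-bis(TBSO)-3',5'-diprenylacetophenone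
Conditions: TBSCl (2.3 equiv), imidazole, DMF, rt
Reagents that add atoms: tert-butyldimethylsilyl chloride CC(C)(C)[Si](C)(C)Cl
Why: Silyl ether formation should stop at the bis-ether because the last hydroxyl group is held in a hydrogen bond to the acetyl carbonyl.

Step 3
Reactants: 4 2'-hydroxy-4',6'-bis(TBSO)-3',5'-diprenylacetophenone
Product: 6 5,7-bis(TBSO)-6,8-diprenylchromone, via enaminone 5 (not isolated)
Conditions: DMF dimethyl acetal (3 equiv), toluene, 90 °C; concentrate; then 1 M aq HCl, CH2Cl2, rt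
Reagents that add atoms: N,N-dimethylformamide dimethyl acetal COC(OC)N(C)C
Why: This is the enaminone chromone synthesis: condensation at the acetyl CH3, then acid-promoted addition of the free phenol and loss of dimethylamine, which closes ring C.

Step 4
Reactants: 7 5-bromo-2,4-dihydroxybenzaldehyde
Product: 8 5-bromo-2-hydroxy-4-(TBSO)benzaldehyde
Conditions: TBSCl (1.05 equiv), imidazole, CH2Cl2, 0 °C
Reagents that add atoms: tert-butyldimethylsilyl chloride CC(C)(C)[Si](C)(C)Cl
Why: Silylation should be selective for the 4-OH, since the 2-OH is chelated to the aldehyde; this tells the later O2' apart from O4'.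

Step 5
Reactants: 8 5-bromo-2-hydroxy-4-(TBSO)benzaldehyde
Product: 9 5-(5,5-dimethyl-1,3,2-dioxaborinan-2-yl)-2-hydroxy-4-(TBSO)benzaldehyde
Conditions: bis(neopentyl glycolato)diboron (1.2 equiv), PdCl2(dppf) (3 mol%), KOAc (3 equiv), 1,4-dioxane, 85 °C
Reagents that add atoms: bis(neopentyl glycolato)diboron CC1(C)COB(OC1)B1OCC(C)(C)CO1
Why: In this Miyaura borylation the aldehyde, chelated phenol and aryl silyl ether tolerate KOAc, and the neopentyl glycol ester is chosen because it transmetalates to a rhodium hydroxide without added base.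

Step 6
Reactants: 6 5,7-bis(TBSO)-6,8-diprenylchromone; 9 boronate aldehyde
Product: 10 (2S)-5,7,2'-tris(TBSO)-5'-formyl-4'-hydroxy-6,8-diprenylflavanone
Conditions: 9 (1.8 equiv), [Rh(OH)(cod)]2 (2.5 mol%), (S)-2,2'-bis[bis(3,4,5-trifluorophenyl)phosphino]-6,6'-dimethoxybiphenyl (5.5 mol%), toluene/H2O, 35 °C
Reagents that add atoms: none
Why: In this Hayashi-Miyaura asymmetric 1,4-addition to a chromone the (S)-biaryl bisphosphine should deliver the aryl group to the Re face of C2 (2S, the sense known for (S)-BINAP with cyclohexenone), neutral protonolysis of the oxa-allyl rhodium keeps ring C closed, and the electron-rich chelated aldehyde is a poor 1,2-acceptor.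

Step 7
Reactants: 10 (2S)-5,7,2'-tris(TBSO)-5'-formyl-4'-hydroxy-6,8-diprenylflavanone
Product: 11 (2S)-4'-(tert-butoxycarbonyloxy)-5,7,2'-tris(TBSO)-5'-formyl-6,8-diprenylflavanone
Conditions: Boc2O (1.1 equiv), DMAP (5 mol%), CH2Cl2, 0 °C
Reagents that add atoms: di-tert-butyl dicarbonate CC(C)(C)OC(=O)OC(=O)OC(C)(C)C
Why: DMAP-catalysed O-acylation acts on the only free hydroxyl group, and its phenoxide character is drawn into the ortho aldehyde, so it should not open ring C.

Step 8
Reactants: 12 5-bromoresorcinol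
Product: 13 1-bromo-3,5-bis(TBSO)benzene
Conditions: TBSCl (2.3 equiv), imidazole, DMF, rt
Reagents that add atoms: tert-butyldimethylsilyl chloride CC(C)(C)[Si](C)(C)Cl
Why: Standard silyl ether formation on both phenols gives a bromide fit for magnesium insertion.

Step 9
Reactants: 14 4-(TBSO)benzyl alcohol; 15 (1S,4S,5S)-isothiocineole
Product: 16 (1S,4S,5S,6S)-6-[4-(TBSO)benzyl]-4,7,7-trimethyl-6-thioniabicyclo[3.2.1]octane triflate
Conditions: 15 (1.1 equiv), TfOH (1.0 equiv), CH2Cl2, -40 to 0 °C; precipitation from Et2O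
Reagents that add atoms: trifluoromethanesulfonic acid OS(=O)(=O)C(F)(F)F
Why: In this acid-promoted SN1 S-alkylation the p-siloxybenzyl cation from 14 is captured by the exo lone pair of the sulfide (anti to the three-carbon bridge), which should give one sulfonium diastereomer, and a fluoride-free acid spares the silyl ether.

Step 10
Reactants: 11 Boc-protected flavanone aldehyde; 13 1-bromo-3,5-bis(TBSO)benzene; 16 sulfonium triflate
Product: 22 hexa-TBS ether of the target (2S,αR,βR), via arylmagnesium bromide 17 (not isolated), via sulfonium benzylide 18 (not isolated), via magnesium phenoxide carbonate 19 (not isolated), via ortho-quinone methide 20 (not isolated), via betaine 21 (not isolated)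
Conditions: (a) 13, Mg, THF, 50 °C, titrate; (b) 16, LiN(SiMe3)2 (1.0 equiv to 16), THF, -78 °C; (c) 17 (1.0 equiv) added to 11, THF, -78 °C, 30 min, then cold 18 (1.3 equiv) by cannula, -78 to -20 °C; pH 7 buffer
Reagents that add atoms: none
Why: Proposed new method: 17 adds to the aldehyde of 11 with an O-to-O shift of the Boc group to give 19, the magnesium phenoxide expels tert-butyl carbonate to give the (E)-quinone methide 20, ylide 18 adds to its methide carbon to give 21, and the rearomatised 4'-phenoxide displaces the sulfide. The closest known reaction types are the generation of ortho-quinone methides from O-Boc salicylaldehydes with Grignard reagents, the trans-selective [4+1] annulation of ortho-quinone methides with carbonyl-stabilised sulfur ylides, and the epoxidation of aldehydes with isothiocineole benzylides; new are their merger in one flask and the use of a chiral semi-stabilised benzylide on a quinone methide. Ring D closes by 5-exo-tet SN2 attack of O4' on Cα with inversion, after the Cα–Cβ bond has formed by 1,4-addition. Cα is controlled by the sulfide: the exo-bound ylide holds its aryl group syn to the sulfur lone pair and the CMe2 group shields one face, so the Si face should bond and inversion should give αR. Cβ is controlled by the open transition state that places the two aryl groups anti and the sulfonium group away from ring B (Re face of the methide carbon, βR), which is also the rotamer that closes directly to the trans ring. The step needs addition to the aldehyde and not to the C4 ketone (hindered and tri-oxygenated, -78 °C), capture of 20 by 18 and not by 17 (no excess of 17), and an intact ring C (18 is too weak a base for C3–H, and the 4'-phenoxide has a far better leaving group at Cβ and then at Cα than O1).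

Step 11
Reactants: 22 hexa-TBS ether of the target
Product: 23 target (2S,αR,βR)
Conditions: Et3N·3HF (excess), THF, rt
Reagents that add atoms: none
Why: Fluoride cleaves all six aryl silyl ethers in a weakly acidic buffered medium, which has no base to racemise C2 through ring opening and no strong acid to cyclise prenyl groups onto phenols or ionise Cα.

Compound list
1 | 2',4',6'-trihydroxyacetophenone | CC(=O)c1c(O)cc(O)cc1O | starting material
2 | prenyl bromide (1-bromo-3-methylbut-2-ene) | CC(C)=CCBr | starting material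
3 | 2',4',6'-trihydroxy-3',5'-diprenylacetophenone | CC(=O)c1c(O)c(CC=C(C)C)c(O)c(CC=C(C)C)c1O | intermediate
4 | 2'-hydroxy-4',6'-bis(TBSO)-3',5'-diprenylacetophenone | CC(=O)c1c(O)c(CC=C(C)C)c(O[Si](C)(C)C(C)(C)C)c(CC=C(C)C)c1O[Si](C)(C)C(C)(C)C | intermediate
5 | (E)-3-(dimethylamino)prop-2-en-1-one (enaminone) derived from 4 | CN(C)/C=C/C(=O)c1c(O)c(CC=C(C)C)c(O[Si](C)(C)C(C)(C)C)c(CC=C(C)C)c1O[Si](C)(C)C(C)(C)C | intermediate
6 | 5,7-bis(TBSO)-6,8-diprenylchromone | O=c1ccoc2c(CC=C(C)C)c(O[Si](C)(C)C(C)(C)C)c(CC=C(C)C)c(O[Si](C)(C)C(C)(C)C)c12 | intermediate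
7 | 5-bromo-2,4-dihydroxybenzaldehyde | O=Cc1cc(Br)c(O)cc1O | starting material
8 | 5-bromo-2-hydroxy-4-(TBSO)benzaldehyde | O=Cc1cc(Br)c(O[Si](C)(C)C(C)(C)C)cc1O | intermediate
9 | 5-(5,5-dimethyl-1,3,2-dioxaborinan-2-yl)-2-hydroxy-4-(TBSO)benzaldehyde | O=Cc1cc(B2OCC(C)(C)CO2)c(O[Si](C)(C)C(C)(C)C)cc1O | intermediate
10 | (2S)-5,7,2'-tris(TBSO)-5'-formyl-4'-hydroxy-6,8-diprenylflavanone | CC(C)=CCc1c(O[Si](C)(C)C(C)(C)C)c(CC=C(C)C)c2c(c1O[Si](C)(C)C(C)(C)C)C(=O)C[C@@H](c1cc(C=O)c(O)cc1O[Si](C)(C)C(C)(C)C)O2 | intermediate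
11 | (2S)-4'-(tert-butoxycarbonyloxy)-5,7,2'-tris(TBSO)-5'-formyl-6,8-diprenylflavanone | CC(C)=CCc1c(O[Si](C)(C)C(C)(C)C)c(CC=C(C)C)c2c(c1O[Si](C)(C)C(C)(C)C)C(=O)C[C@@H](c1cc(C=O)c(OC(=O)OC(C)(C)C)cc1O[Si](C)(C)C(C)(C)C)O2 | intermediate
12 | 5-bromoresorcinol | Oc1cc(O)cc(Br)c1 | starting material
13 | 1-bromo-3,5-bis(TBSO)benzene | CC(C)(C)[Si](C)(C)Oc1cc(Br)cc(O[Si](C)(C)C(C)(C)C)c1 | intermediate
14 | 4-(TBSO)benzyl alcohol | OCc1ccc(O[Si](C)(C)C(C)(C)C)cc1 | starting material
15 | (1S,4S,5S)-isothiocineole (4,7,7-trimethyl-6-thiabicyclo[3.2.1]octane) | C[C@H]1CC[C@H]2C[C@@H]1SC2(C)C | starting material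
16 | (1S,4S,5S,6S)-6-[4-(TBSO)benzyl]-4,7,7-trimethyl-6-thioniabicyclo[3.2.1]octane triflate (benzyl group exo on sulfur) | C[C@H]1CC[C@H]2C[C@@H]1[S@+](Cc1ccc(O[Si](C)(C)C(C)(C)C)cc1)C2(C)C.[O-]S(=O)(=O)C(F)(F)F | intermediate
17 | 3,5-bis(TBSO)phenylmagnesium bromide | CC(C)(C)[Si](C)(C)Oc1cc([Mg]Br)cc(O[Si](C)(C)C(C)(C)C)c1 | intermediate
18 | sulfonium 4-(TBSO)benzylide derived from 16 | C[C@H]1CC[C@H]2C[C@@H]1[S@+]([CH-]c1ccc(O[Si](C)(C)C(C)(C)C)cc1)C2(C)C | intermediate
19 | bromomagnesium 4'-phenoxide of the (2S)-flavanone carrying CH(OBoc)[3,5-bis(TBSO)phenyl] at C5' (both Cβ epimers) | CC(C)=CCc1c(O[Si](C)(C)C(C)(C)C)c(CC=C(C)C)c2c(c1O[Si](C)(C)C(C)(C)C)C(=O)C[C@@H](c1cc(C(OC(=O)OC(C)(C)C)c3cc(O[Si](C)(C)C(C)(C)C)cc(O[Si](C)(C)C(C)(C)C)c3)c(O[Mg]Br)cc1O[Si](C)(C)C(C)(C)C)O2 | intermediate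
20 | (E)-ortho-quinone methide of ring B (C4'=O, C5'=Cβ–aryl, aryl anti to the carbonyl group), 2S | CC(C)=CCc1c(O[Si](C)(C)C(C)(C)C)c(CC=C(C)C)c2c(c1O[Si](C)(C)C(C)(C)C)C(=O)C[C@@H](C1=C/C(=C\c3cc(O[Si](C)(C)C(C)(C)C)cc(O[Si](C)(C)C(C)(C)C)c3)C(=O)C=C1O[Si](C)(C)C(C)(C)C)O2 | intermediate
21 | betaine: 4'-phenoxide with Cβ (R) bound to the sulfonium-bearing Cα (S), 2S | C[C@H]1CC[C@H]2C[C@@H]1[S@+]([C@H](c1ccc(O[Si](C)(C)C(C)(C)C)cc1)[C@H](c1cc(O[Si](C)(C)C(C)(C)C)cc(O[Si](C)(C)C(C)(C)C)c1)c1cc([C@@H]3CC(=O)c4c(O[Si](C)(C)C(C)(C)C)c(CC=C(C)C)c(O[Si](C)(C)C(C)(C)C)c(CC=C(C)C)c4O3)c(O[Si](C)(C)C(C)(C)C)cc1[O-])C2(C)C | intermediate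
22 | hexa-TBS ether of the target, (2S,αR,βR), ring D trans | CC(C)=CCc1c(O[Si](C)(C)C(C)(C)C)c(CC=C(C)C)c2c(c1O[Si](C)(C)C(C)(C)C)C(=O)C[C@@H](c1cc3c(cc1O[Si](C)(C)C(C)(C)C)O[C@@H](c1ccc(O[Si](C)(C)C(C)(C)C)cc1)[C@@H]3c1cc(O[Si](C)(C)C(C)(C)C)cc(O[Si](C)(C)C(C)(C)C)c1)O2 | intermediate
23 | CNP0230984.1, (2S)-5,7-dihydroxy-6,8-diprenyl-2-[(2R,3R)-3-(3,5-dihydroxyphenyl)-6-hydroxy-2-(4-hydroxyphenyl)-2,3-dihydrobenzofuran-5-yl]chroman-4-one | CC(C)=CCc1c(O)c(CC=C(C)C)c2c(c1O)C(=O)C[C@@H](c1cc3c(cc1O)O[C@@H](c1ccc(O)cc1)[C@@H]3c1cc(O)cc(O)c1)O2 | target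

Total step count: 11. Longest linear sequence: 7 steps (1, 2, 3, 6, 7, 10, 11).

Steps most likely to fail

Step 10. Three things may go wrong:
- Facial selectivity at the methide carbon may be poor.
- The ring closure may drift from SN2 towards ionisation at the p-siloxybenzyl carbon, which would blur the link between the sulfide and Cβ.
- The Grignard reagent may capture the quinone methide before the ylide does.

The fallback uses known chemistry. It makes the Cα–Cβ bond by enantioselective C–H insertion of a donor/donor rhodium carbene on the ring B fragment, at a point where ring C already exists in 6. It sets out from 8 and comes back at 22. Mitsunobu etherification of 8 with 14 (PPh3, DIAD) gives the benzyl ether aldehyde F1. Addition of 17 gives the benzhydrol F2, which MnO2 oxidises to the benzophenone F3. Hydrazine hydrate gives the hydrazone F4, and MnO2 gives the diaryldiazomethane F5. Rh2(R-PTAD)4 (or its antipode, whichever gives βR) converts F5 by insertion into the O–CH2 bond into the cis-dihydrobenzofuran F6. Catalytic TFA in CH2Cl2 epimerises Cα through the p-siloxybenzyl cation to the trans-dihydrobenzofuran F7. Miyaura borylation as in step 5 gives the boronate F8, and F8 adds to 6 under the conditions of step 6 to give 22.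

Step 6. Protodeboronation of the hindered, electron-rich boronate may outrun insertion into the sluggish chromone, and aryl transfer to the aldehyde may compete. The fallback masks the aldehyde and changes the metal. It sets out from 9 and comes back at 10. HC(OMe)3 with catalytic PPTS converts 9 into the dimethyl acetal boronate F9. F9 is added to 6 by the cationic divalent palladium conjugate addition (Pd(OCOCF3)2, the t-BuPyOx enantiomer that gives 2S, NH4PF6, H2O, ClCH2CH2Cl, 60 °C) to give the acetal flavanone F10. PPTS in wet acetone then releases 10.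

Step 1. Alkylation may run on to geminal diprenylated, dearomatised products or go to oxygen. The fallback brings in the carbon chains by rearrangement and builds the prenyl termini by metathesis. It sets out from 1 and comes back at 3. Allyl bromide with K2CO3 in acetone gives the bis(allyl ether) F11. Heating in N,N-diethylaniline (double aromatic Claisen rearrangement, with a para shift if C5' is filled first) gives the diallyl triol F12. Cross metathesis with 2-methylbut-2-ene and the second-generation Grubbs catalyst gives 3.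

Further compounds
F1 | step 10 | 5-bromo-4-(TBSO)-2-[4-(TBSO)benzyloxy]benzaldehyde | O=Cc1cc(Br)c(O[Si](C)(C)C(C)(C)C)cc1OCc1ccc(O[Si](C)(C)C(C)(C)C)cc1
F2 | step 10 | [3,5-bis(TBSO)phenyl]{5-bromo-4-(TBSO)-2-[4-(TBSO)benzyloxy]phenyl}methanol (racemic) | OC(c1cc(O[Si](C)(C)C(C)(C)C)cc(O[Si](C)(C)C(C)(C)C)c1)c1cc(Br)c(O[Si](C)(C)C(C)(C)C)cc1OCc1ccc(O[Si](C)(C)C(C)(C)C)cc1
F3 | step 10 | corresponding benzophenone | O=C(c1cc(O[Si](C)(C)C(C)(C)C)cc(O[Si](C)(C)C(C)(C)C)c1)c1cc(Br)c(O[Si](C)(C)C(C)(C)C)cc1OCc1ccc(O[Si](C)(C)C(C)(C)C)cc1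
F4 | step 10 | hydrazone of F3 | NN=C(c1cc(O[Si](C)(C)C(C)(C)C)cc(O[Si](C)(C)C(C)(C)C)c1)c1cc(Br)c(O[Si](C)(C)C(C)(C)C)cc1OCc1ccc(O[Si](C)(C)C(C)(C)C)cc1
F5 | step 10 | diaryldiazomethane from F4 | [N-]=[N+]=C(c1cc(O[Si](C)(C)C(C)(C)C)cc(O[Si](C)(C)C(C)(C)C)c1)c1cc(Br)c(O[Si](C)(C)C(C)(C)C)cc1OCc1ccc(O[Si](C)(C)C(C)(C)C)cc1
F6 | step 10 | (2S,3R)-cis-5-bromo-6-(TBSO)-2-[4-(TBSO)phenyl]-3-[3,5-bis(TBSO)phenyl]-2,3-dihydrobenzofuran | Brc1cc2c(cc1O[Si](C)(C)C(C)(C)C)O[C@H](c1ccc(O[Si](C)(C)C(C)(C)C)cc1)[C@@H]2c1cc(O[Si](C)(C)C(C)(C)C)cc(O[Si](C)(C)C(C)(C)C)c1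
F7 | step 10 | (2R,3R)-trans isomer of F6 | Brc1cc2c(cc1O[Si](C)(C)C(C)(C)C)O[C@@H](c1ccc(O[Si](C)(C)C(C)(C)C)cc1)[C@@H]2c1cc(O[Si](C)(C)C(C)(C)C)cc(O[Si](C)(C)C(C)(C)C)c1
F8 | step 10 | 5-(5,5-dimethyl-1,3,2-dioxaborinan-2-yl) analogue of F7 | CC1(C)COB(OC1)c1cc2c(cc1O[Si](C)(C)C(C)(C)C)O[C@@H](c1ccc(O[Si](C)(C)C(C)(C)C)cc1)[C@@H]2c1cc(O[Si](C)(C)C(C)(C)C)cc(O[Si](C)(C)C(C)(C)C)c1
F9 | step 6 | dimethyl acetal of 9 | COC(OC)c1cc(B2OCC(C)(C)CO2)c(O[Si](C)(C)C(C)(C)C)cc1O
F10 | step 6 | (2S)-5'-(dimethoxymethyl) analogue of 10 | CC(C)=CCc1c(O[Si](C)(C)C(C)(C)C)c(CC=C(C)C)c2c(c1O[Si](C)(C)C(C)(C)C)C(=O)C[C@@H](c1cc(C(OC)OC)c(O)cc1O[Si](C)(C)C(C)(C)C)O2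
F11 | step 1 | 2'-hydroxy-4',6'-bis(allyloxy)acetophenone | CC(=O)c1c(O)cc(OCC=C)cc1OCC=C
F12 | step 1 | 3',5'-diallyl-2',4',6'-trihydroxyacetophenone | CC(=O)c1c(O)c(CC=C)c(O)c(CC=C)c1O
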